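(The readings are simulated for an exercise.)

Start from slowness. In the violet run, isomer of the product reads 5 % at 40.0 s, less than the target's 68 %. So follow the ratio of isomer to target, in powers of ten.

| flask | substrate | remark | time |
|---|---|---|---|
| violet | 0.25 M | run made earlier |  |
| flask | 0.50 M |  | 3.0 min |

violet run (percent of the substrate charged)

| time / s | isomer of the product / % | target / % |
|---|---|---|
| 10.0 | 0 | 36 |
| 12.0 | 3 | 37 |
| 20.0 | 2 | 52 |
| 25.0 | 2 | 60 |
| 30.0 | 7 | 62 |
| 40.0 | 5 | 68 |

(each reading ± 1.5 percentage points)

- a reading or a percentage of target counts all its forms, free or not

* ratio of isomer of the product to target at 1.2 s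
* ratio of isomer of the product to target at 3.0 min
* which of isomer of the product and target there is more of at 3.0 min

1. Pool the violet readings, since the scatter is 1.5 percentage points. The first four have mean time 16.8 s and ratio 0.0378. The last two have 35.0 s and 0.0923.

2. Take logarithms. The ratio climbs 1.22 decades per decade of time. A parallel route gives zero, and target turning into isomer gives about one.

3. Define the clock: the ratio gained per second while the ratio is small. The early group gives 0.00226 /s and the late group 0.00264 /s. These are separate readings, and they agree within scatter, so take 0.00245 /s. Assume first-order steps, so the clock ignores the charge.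

4. Go down to 1.2 s. The clock gives 0.00294. The ratio is small there, so any return of isomer is negligible. Trust this.

5. Go up to 3.0 min. The clock gives 0.441, while holding the late ratio gives 0.0923. The two ways part, so find the cheat. The line cheats: the clock is defined while the ratio is small, yet 0.441 is not small, and 3.0 min is later than the last reading at 40.0 s. The held ratio is my judgement too, as the violet run has no reading after that time. Distrust the line and commit to 0.0923, with target ahead.

The forecast, saying “I lean towards the consecutive route but hedge between them”, gives 0.03 and 0.4, both higher than my numbers, with target in the lead.

    substrate ⇌ intermediate A (K = 1.90, k = 0.0447 /s)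
    substrate ⇌ intermediate B (K = 2.68, k = 0.0965 /s)
    intermediate B → target (k = 0.343 /s)
    intermediate B ⇌ intermediate C (K = 0.730, k = 0.0325 /s)
    substrate ⇌ intermediate C (k = 0.0735 /s)
    crystals ⇌ target, rate k6*(cs6 - [target]) while solid is left; crystals form when [target] > cs6 (solubility = 0.240 M, k = 3.31 /s)
    target ⇌ isomer of the product (K = 0.110, k = 0.00380 /s)
    2 substrate → self-condensation product (k = 9.00 × 10⁻⁵ /M/s)

The flask gives 0.00159 at 1.2 s, and the clock stands at twice that; the neighbour charged with 2.0 M gives the same 0.00159. At 3.0 min the flask gives 0.0572, with target ahead at 92.2 %. Target and isomer relax, both ways together, with half-life 0.301 min, and 3.0 min is ten times that, so kinetic control has given way to thermodynamic control. Isomer in the flask reads 5.27 % at 3.00 min and 5.28 % at 30.0 min, and in the neighbour 1.32 % at 3.00 min.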